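Numbering (also used as spiro locants): ring A = C1 (bears the exocyclic CH2), C2, C3, C4 (CHBr), C5 (CMe2), C6 (spiro); ring B = C6, C7, C8, C9 (CMeBr), C10 (CHCl), C11.
Cuts, in retrosynthetic order: C9–Br and C10–Cl go back to a cis-9,10-diol and its C10 oxygen to an acetyl group; then C9–C10, because C9 (methyl plus heteroatom) lies 1,4 to the spiro carbon and C10 carries the acetyl, so ring B is the intramolecular aldol of two identical 3-oxobutyl arms on C6; then C1=CH2, C5–C6, C2–C3 and C6=C7.
Forward: both arms are assembled on the future C6 (alkylation, olefination), the bromochloride chain is joined at C2–C3, ring A closes at C5–C6 by a bromonium cyclisation, C1 is methylenated, and ring B closes last in the aldol.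
Stereochemistry: C4 comes from a catalytic enantioselective bromochlorination of prenol and passes unchanged through the bromonium ion; C6, C9 and C10 arise together in the amine-catalysed aldol; C10 is then inverted by chloride on a cyclic sulfate and C9 is substituted with retention through a chloronium ion.

Key step: step 11

Assumption: the handedness of the two chiral catalysts can be chosen by trial: ligand L* (the salicylaldimine of 2-amino-1,1,2-triphenylethanol and 3,5-di-tert-butylsalicylaldehyde) is used as the enantiomer that gives (R)-8, and the cinchona primary amine as the pseudo-enantiomer that makes the arm cis to the C4 bromine the enamine donor.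

Step 1
Reactants: 1 dimethyl (2-oxopropyl)phosphonate; 2 2-(2-bromoethyl)-2-methyl-1,3-dioxolane
Product: 3 dimethyl [5-(2-methyl-1,3-dioxolan-2-yl)-2-oxopentan-3-yl]phosphonate (racemic)
Conditions: NaH, DMF, 0 °C; then 2, NaI (cat.), 60 °C
Reagents that add atoms: none
Why: C-alkylation of the sodium salt of a β-ketophosphonate by a primary bromide (iodide-assisted SN2) puts the first masked 3-oxobutyl arm on the future C6, and the new stereocentre does not matter because it becomes sp2 in step 3.

Step 2
Reactants: 4 ethyl 2-(2-methyl-1,3-dioxolan-2-yl)acetate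
Product: 5 2-(2-methyl-1,3-dioxolan-2-yl)acetaldehyde
Conditions: iBu2AlH, CH2Cl2, −78 °C; aq. potassium sodium tartrate
Reagents that add atoms: none
Why: partial reduction of an ester to the aldehyde by the aluminium hydride at low temperature stops at the tetrahedral aluminate, which collapses only on work-up, and no stereocentre is formed.

Step 3
Reactants: 3 dimethyl [5-(2-methyl-1,3-dioxolan-2-yl)-2-oxopentan-3-yl]phosphonate; 5 2-(2-methyl-1,3-dioxolan-2-yl)acetaldehyde
Product: 6 5-(2-methyl-1,3-dioxolan-2-yl)-3-[2-(2-methyl-1,3-dioxolan-2-yl)ethyl]pent-3-en-2-one (E/Z mixture)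
Conditions: Ba(OH)2, THF/H2O (40:1), rt
Reagents that add atoms: none
Why: Horner–Wadsworth–Emmons olefination of the α-substituted β-ketophosphonate under mild hydroxide conditions attaches the second arm to C6 as an alkylidene, and the alkene geometry is immaterial because both arms become identical in step 7.

Step 4
Reactants: 7 3-methylbut-2-en-1-ol (prenol)
Product: 8 (2R)-2-bromo-3-chloro-3-methylbutan-1-ol
Conditions: NBS, ClTi(OiPr)3, ligand L* (20 mol %; the enantiomer that delivers the (2R) product), hexanes, −20 °C
Reagents that add atoms: N-bromosuccinimide, O=C1CCC(=O)N1Br; chlorotitanium triisopropoxide, CC(C)O[Ti](Cl)(OC(C)C)OC(C)C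
Why: catalytic enantioselective bromochlorination of an allylic alcohol, in which the titanium-bound alkoxide and the chiral ligand direct bromonium formation to one alkene face and chloride opens the ion at the tertiary carbon, sets the future C4 as (R).

Step 5
Reactants: 8 (2R)-2-bromo-3-chloro-3-methylbutan-1-ol
Product: 9 (2R)-2-bromo-3-chloro-3-methylbutyl trifluoromethanesulfonate
Conditions: Tf2O, 2,6-lutidine, CH2Cl2, −78 °C; used cold without storage
Reagents that add atoms: trifluoromethanesulfonic anhydride, O=S(=O)(OS(=O)(=O)C(F)(F)F)C(F)(F)F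
Why: O-sulfonylation of the primary alcohol gives a leaving group reactive enough for enolate alkylation next to the electron-poor CHBr carbon, and the stereocentre is not touched.

Step 6
Reactants: 6 5-(2-methyl-1,3-dioxolan-2-yl)-3-[2-(2-methyl-1,3-dioxolan-2-yl)ethyl]pent-3-en-2-one; 9 (2R)-2-bromo-3-chloro-3-methylbutyl trifluoromethanesulfonate
Product: 10 (7R)-7-bromo-8-chloro-8-methyl-1-(2-methyl-1,3-dioxolan-2-yl)-3-[2-(2-methyl-1,3-dioxolan-2-yl)ethyl]non-2-en-4-one
Conditions: LiN(iPr)2, THF, −78 °C; then 9, −78 to −40 °C
Reagents that add atoms: none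
Why: kinetic deprotonation of the methyl group (the α′ position of the enone) gives the cross-conjugated lithium dienolate, which is alkylated by the primary triflate in an SN2 reaction much faster than by the hindered secondary bromide or the tertiary chloride, forming C2–C3 without touching C4.

Step 7
Reactants: 10 (7R)-7-bromo-8-chloro-8-methyl-1-(2-methyl-1,3-dioxolan-2-yl)-3-[2-(2-methyl-1,3-dioxolan-2-yl)ethyl]non-2-en-4-one
Product: 11 {[(7R)-7-bromo-8-chloro-8-methyl-1-(2-methyl-1,3-dioxolan-2-yl)-3-[2-(2-methyl-1,3-dioxolan-2-yl)ethyl]non-3-en-4-yl]oxy}triethylsilane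
Conditions: Et3SiH, RhCl(PPh3)3 (2 mol %), toluene, 50 °C
Reagents that add atoms: triethylsilane, CC[SiH](CC)CC
Why: rhodium-catalysed 1,4-hydrosilylation of the enone delivers hydride to C7 and silicon to oxygen, so the tetrasubstituted C1=C6 enol silane forms regiospecifically (enolisation of the saturated ketone could not be trusted to choose C6 over C2) and has no geometric isomers because C6 now carries two identical arms.

Step 8
Reactants: 11 {[(7R)-7-bromo-8-chloro-8-methyl-1-(2-methyl-1,3-dioxolan-2-yl)-3-[2-(2-methyl-1,3-dioxolan-2-yl)ethyl]non-3-en-4-yl]oxy}triethylsilane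
Product: 12 (4R)-4-bromo-3,3-dimethyl-2,2-bis[2-(2-methyl-1,3-dioxolan-2-yl)ethyl]cyclohexan-1-one
Conditions: (CF3)2CHOH (0.02 M), 2,6-di-tert-butyl-4-methylpyridine, 0 °C to rt
Reagents that add atoms: none
Why: solvolytic ionisation of the tertiary chloride in the ionising, weakly nucleophilic alcohol is assisted by the neighbouring bromine and gives the enantiopure bromonium ion, which the enol silane carbon C6 opens at the tertiary carbon C5 in a chair-like 6-endo bromonium (cation–olefin) cyclisation that closes ring A, C4 never being a reacting centre and so staying (R).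

Step 9
Reactants: 12 (4R)-4-bromo-3,3-dimethyl-2,2-bis[2-(2-methyl-1,3-dioxolan-2-yl)ethyl]cyclohexan-1-one
Product: 13 2,2'-{[(3R)-3-bromo-2,2-dimethyl-6-methylidenecyclohexane-1,1-diyl]di(ethane-2,1-diyl)}bis(2-methyl-1,3-dioxolane)
Conditions: Cp2TiMe2, toluene, 75 °C, dark
Reagents that add atoms: dimethyltitanocene, [CH3-].[CH3-].[Ti+4].c1cc[cH-]c1.c1cc[cH-]c1
Why: Petasis methylenation (titanium methylidene, oxatitanacyclobutane, cycloreversion) is non-basic, so the hindered and enolisable C1 ketone should become the exocyclic methylene without elimination of the secondary bromide or loss of the ketals.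

Step 10
Reactants: 13 2,2'-{[(3R)-3-bromo-2,2-dimethyl-6-methylidenecyclohexane-1,1-diyl]di(ethane-2,1-diyl)}bis(2-methyl-1,3-dioxolane)
Product: 14 4,4'-[(3R)-3-bromo-2,2-dimethyl-6-methylidenecyclohexane-1,1-diyl]di(butan-2-one)
Conditions: PPTS, acetone/H2O (5:1), 55 °C
Reagents that add atoms: water, O
Why: acid-catalysed ketal hydrolysis unmasks both methyl ketones under conditions too mild to isomerise the exocyclic alkene or to start aldolisation.

Step 11
Reactants: 14 4,4'-[(3R)-3-bromo-2,2-dimethyl-6-methylidenecyclohexane-1,1-diyl]di(butan-2-one)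
Product: 15 1-[(4R,6S,9R,10S)-4-bromo-9-hydroxy-5,5,9-trimethyl-1-methylidenespiro[5.5]undecan-10-yl]ethan-1-one
Conditions: 9-amino-9-deoxy-epi-quinine or 9-amino-9-deoxy-epi-quinidine (20 mol %; the pseudo-enantiomer that gives 15), CF3CO2H (40 mol %), toluene, 0 °C to rt
Reagents that add atoms: none
Why: Proposed new method: the primary amine of the catalyst condenses with the methyl ketone of one arm, the internal enamine carbon C10 adds to the C9 carbonyl of the other arm while the protonated quinuclidine binds and orients that carbonyl, and hydrolysis of the iminium ion releases the ketol. The closest known reactions are the cinchona primary-amine desymmetrising aldol cyclisations of 4-substituted heptane-2,6-diones and amine-catalysed enolexo aldolisations of 1,7-dicarbonyl compounds; a ketone-to-ketone enolexo addition that also selects between two arms on a quaternary carbon has not been shown. Ring B closes in the 6-(enolexo)-exo-trig mode, forming C9–C10. C6 becomes stereogenic through the choice of the donor arm (the arm cis to the C4 bromine must become C11–C10), which the chiral amine controls; C9 is set in the chair transition state that places C1 axial on C6, the C9 methyl equatorial and the carbonyl oxygen axial toward the ammonium group; C10 ends with its acetyl equatorial and cis to the hydroxyl, a position it can also reach by epimerisation through the enamine. The step needs arm selection and must stop at the ketol: the substrate helps because its only carbonyls are the two arm ketones (C1 is already an alkene), only the internal α-carbon can reach the other ketone through a six-membered ring, and the two arms differ clearly (one axial, one equatorial on ring A), while low temperature and a small acid load should keep dehydration and retro-aldol scrambling slow.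

Step 12
Reactants: 15 1-[(4R,6S,9R,10S)-4-bromo-9-hydroxy-5,5,9-trimethyl-1-methylidenespiro[5.5]undecan-10-yl]ethan-1-one
Product: 16 1-[(4R,6S,9R,10S)-4-bromo-5,5,9-trimethyl-1-methylidene-9-(trimethylsilyloxy)spiro[5.5]undecan-10-yl]ethan-1-one
Conditions: N-(trimethylsilyl)imidazole, CH2Cl2, rt
Reagents that add atoms: N-(trimethylsilyl)imidazole, C[Si](C)(C)n1ccnc1
Why: O-silylation of the tertiary hydroxyl with a neutral silyl-transfer reagent blocks retro-aldol cleavage and dehydration of the ketol in the Lewis-acidic oxidation that follows, without enolising the ketone.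

Step 13
Reactants: 16 1-[(4R,6S,9R,10S)-4-bromo-5,5,9-trimethyl-1-methylidene-9-(trimethylsilyloxy)spiro[5.5]undecan-10-yl]ethan-1-one
Product: 17 (4R,6S,9R,10S)-4-bromo-5,5,9-trimethyl-1-methylidene-9-(trimethylsilyloxy)spiro[5.5]undecan-10-yl acetate
Conditions: Me3SiOOSiMe3, SnCl4 (15 mol %), trans-cyclohexane-1,2-diamine (15 mol %), 4 Å MS, CH2Cl2, rt
Reagents that add atoms: bis(trimethylsilyl) peroxide, C[Si](C)(C)OO[Si](C)(C)C
Why: Baeyer–Villiger oxidation with the silyl peroxide under tin Lewis-acid catalysis migrates the secondary carbon C10 in preference to methyl with retention of configuration, and this non-peracid oxidant should leave the exocyclic alkene unepoxidised.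

Step 14
Reactants: 17 (4R,6S,9R,10S)-4-bromo-5,5,9-trimethyl-1-methylidene-9-(trimethylsilyloxy)spiro[5.5]undecan-10-yl acetate
Product: 18 (4R,6S,9R,10S)-4-bromo-5,5,9-trimethyl-1-methylidenespiro[5.5]undecane-9,10-diol
Conditions: K2CO3 (cat.), MeOH, rt
Reagents that add atoms: none
Why: transesterification of the acetate and methanolysis of the trimethylsilyl ether under mild carbonate conditions release the cis-9,10-diol with both stereocentres unchanged.

Step 15
Reactants: 18 (4R,6S,9R,10S)-4-bromo-5,5,9-trimethyl-1-methylidenespiro[5.5]undecane-9,10-diol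
Product: 19 (4R,6S,9R,10S)-4-bromo-5,5,9-trimethyl-1-methylidenespiro[5.5]undecane-9,10-diyl cyclic sulfate
Conditions: NaH, THF, 0 °C; then 1,1'-sulfonyldiimidazole, −20 °C to rt
Reagents that add atoms: 1,1'-sulfonyldiimidazole, O=S(=O)(n1ccnc1)n1ccnc1
Why: double O-sulfonylation of the cis-diol (alkoxide attack on the sulfonyl transfer reagent, then ring closure with loss of the second imidazole) gives the cyclic sulfate directly at the sulfate oxidation level, which avoids the ruthenium tetroxide oxidation of a cyclic sulfite that would cleave the exocyclic alkene.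

Step 16
Reactants: 19 (4R,6S,9R,10S)-4-bromo-5,5,9-trimethyl-1-methylidenespiro[5.5]undecane-9,10-diyl cyclic sulfate
Product: 21 (4R,6S,9R,10R)-4-bromo-10-chloro-5,5,9-trimethyl-1-methylidenespiro[5.5]undecan-9-ol, via lithium chloroalkyl sulfate 20 (not isolated)
Conditions: LiCl, DMF, 50 °C; then H2SO4 (cat.), H2O (2 equiv), THF, rt
Reagents that add atoms: lithium chloride, [Li+].[Cl-]
Why: SN2 opening of the cyclic sulfate by chloride at the secondary carbon C10 (trans-diaxial, backside to the C10–O bond) inverts C10 to the (R)-chloride while the tertiary C9–O bond stays intact, and acid-catalysed hydrolysis of the sulfate monoester by S–O cleavage frees the tertiary alcohol with retention.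

Step 17
Reactants: 21 (4R,6S,9R,10R)-4-bromo-10-chloro-5,5,9-trimethyl-1-methylidenespiro[5.5]undecan-9-ol
Product: 22 (4R,6S,9R,10R)-4,9-dibromo-10-chloro-5,5,9-trimethyl-1-methylidenespiro[5.5]undecane
Conditions: 1-bromo-N,N,2-trimethylprop-1-en-1-amine, CH2Cl2, 0 °C to rt
Reagents that add atoms: 1-bromo-N,N,2-trimethylprop-1-en-1-amine, CC(C)=C(Br)N(C)C
Why: deoxybromination of a tertiary alcohol with an α-bromoenamine under neutral conditions, in which the alkoxy-iminium bromide ionises at C9 with help from the antiperiplanar C10 chlorine and bromide opens the chloronium ion at the tertiary carbon anti to chlorine, should replace the oxygen with net retention (double inversion) while the acid-sensitive exocyclic alkene never meets HBr.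

Compound list
1 | dimethyl (2-oxopropyl)phosphonate | COP(=O)(CC(C)=O)OC | starting material
2 | 2-(2-bromoethyl)-2-methyl-1,3-dioxolane | CC1(CCBr)OCCO1 | starting material
3 | dimethyl [5-(2-methyl-1,3-dioxolan-2-yl)-2-oxopentan-3-yl]phosphonate (racemic) | COP(=O)(OC)C(CCC1(C)OCCO1)C(C)=O | intermediate
4 | ethyl 2-(2-methyl-1,3-dioxolan-2-yl)acetate | CCOC(=O)CC1(C)OCCO1 | starting material
5 | 2-(2-methyl-1,3-dioxolan-2-yl)acetaldehyde | O=CCC1(C)OCCO1 | intermediate
6 | 5-(2-methyl-1,3-dioxolan-2-yl)-3-[2-(2-methyl-1,3-dioxolan-2-yl)ethyl]pent-3-en-2-one (E/Z mixture) | CC(=O)C(CCC1(C)OCCO1)=CCC1(C)OCCO1 | intermediate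
7 | 3-methylbut-2-en-1-ol (prenol) | CC(C)=CCO | starting material
8 | (2R)-2-bromo-3-chloro-3-methylbutan-1-ol | OC[C@@H](Br)C(C)(C)Cl | intermediate
9 | (2R)-2-bromo-3-chloro-3-methylbutyl trifluoromethanesulfonate | O=S(=O)(OC[C@@H](Br)C(C)(C)Cl)C(F)(F)F | intermediate
10 | (7R)-7-bromo-8-chloro-8-methyl-1-(2-methyl-1,3-dioxolan-2-yl)-3-[2-(2-methyl-1,3-dioxolan-2-yl)ethyl]non-2-en-4-one | CC(C)(Cl)[C@H](Br)CCC(=O)C(CCC1(C)OCCO1)=CCC1(C)OCCO1 | intermediate
11 | {[(7R)-7-bromo-8-chloro-8-methyl-1-(2-methyl-1,3-dioxolan-2-yl)-3-[2-(2-methyl-1,3-dioxolan-2-yl)ethyl]non-3-en-4-yl]oxy}triethylsilane | CC(C)(Cl)[C@H](Br)CCC(O[Si](CC)(CC)CC)=C(CCC1(C)OCCO1)CCC1(C)OCCO1 | intermediate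
12 | (4R)-4-bromo-3,3-dimethyl-2,2-bis[2-(2-methyl-1,3-dioxolan-2-yl)ethyl]cyclohexan-1-one | O=C1CC[C@@H](Br)C(C)(C)C1(CCC2(C)OCCO2)CCC2(C)OCCO2 | intermediate
13 | 2,2'-{[(3R)-3-bromo-2,2-dimethyl-6-methylidenecyclohexane-1,1-diyl]di(ethane-2,1-diyl)}bis(2-methyl-1,3-dioxolane) | C=C1CC[C@@H](Br)C(C)(C)C1(CCC2(C)OCCO2)CCC2(C)OCCO2 | intermediate
14 | 4,4'-[(3R)-3-bromo-2,2-dimethyl-6-methylidenecyclohexane-1,1-diyl]di(butan-2-one) | C=C1CC[C@@H](Br)C(C)(C)C1(CCC(C)=O)CCC(C)=O | intermediate
15 | 1-[(4R,6S,9R,10S)-4-bromo-9-hydroxy-5,5,9-trimethyl-1-methylidenespiro[5.5]undecan-10-yl]ethan-1-one | C=C1CC[C@@H](Br)C(C)(C)[C@]12CC[C@@](C)(O)[C@@H](C(C)=O)C2 | intermediate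
16 | 1-[(4R,6S,9R,10S)-4-bromo-5,5,9-trimethyl-1-methylidene-9-(trimethylsilyloxy)spiro[5.5]undecan-10-yl]ethan-1-one | C=C1CC[C@@H](Br)C(C)(C)[C@]12CC[C@@](C)(O[Si](C)(C)C)[C@@H](C(C)=O)C2 | intermediate
17 | (4R,6S,9R,10S)-4-bromo-5,5,9-trimethyl-1-methylidene-9-(trimethylsilyloxy)spiro[5.5]undecan-10-yl acetate | C=C1CC[C@@H](Br)C(C)(C)[C@]12CC[C@@](C)(O[Si](C)(C)C)[C@@H](OC(C)=O)C2 | intermediate
18 | (4R,6S,9R,10S)-4-bromo-5,5,9-trimethyl-1-methylidenespiro[5.5]undecane-9,10-diol | C=C1CC[C@@H](Br)C(C)(C)[C@]12CC[C@@](C)(O)[C@@H](O)C2 | intermediate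
19 | (4R,6S,9R,10S)-4-bromo-5,5,9-trimethyl-1-methylidenespiro[5.5]undecane-9,10-diyl cyclic sulfate | C=C1CC[C@@H](Br)C(C)(C)[C@]12CC[C@@]3(C)OS(=O)(=O)O[C@H]3C2 | intermediate
20 | lithium (4R,6S,9R,10R)-4-bromo-10-chloro-5,5,9-trimethyl-1-methylidenespiro[5.5]undecan-9-yl sulfate (not isolated) | C=C1CC[C@@H](Br)C(C)(C)[C@]12CC[C@@](C)(OS(=O)(=O)[O-])[C@H](Cl)C2.[Li+] | intermediate
21 | (4R,6S,9R,10R)-4-bromo-10-chloro-5,5,9-trimethyl-1-methylidenespiro[5.5]undecan-9-ol | C=C1CC[C@@H](Br)C(C)(C)[C@]12CC[C@@](C)(O)[C@H](Cl)C2 | intermediate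
22 | (4R,6S,9R,10R)-4,9-dibromo-10-chloro-5,5,9-trimethyl-1-methylidenespiro[5.5]undecane | C=C1CC[C@@H](Br)C(C)(C)[C@]12CC[C@@](C)(Br)[C@H](Cl)C2 | target

Total step count: 17.
Longest linear sequence: 14 steps (for example steps 4, 5 and 6 to 17).

Steps most likely to fail

Step 11. The catalyst may select the wrong diastereotopic arm if its preference opposes the bias of the C4 bromide. The ketol may also dehydrate to the conjugated acetylcyclohexene, or retro-aldol reversal may erode the C6 selection. The fallback sets out from 14 and gives up catalyst control for substrate and thermodynamic control with recycling. A base-mediated intramolecular aldol addition (KOH, catalytic, in MeOH at 0 °C) should give 15 together with its arm-exchanged diastereomer 1-[(4R,6R,9S,10R)-4-bromo-9-hydroxy-5,5,9-trimethyl-1-methylidenespiro[5.5]undecan-10-yl]ethan-1-one F1. The two are separated by chromatography. F1 is returned to the same base, where retro-aldol cleavage to 14 and re-closure redistribute it. The fallback comes back to the route at 15.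

Step 8. The enol silane may be protodesilylated by the protic medium before the chloride ionises. The bromonium ion may also be captured at oxygen instead of carbon. Joining two fully substituted carbons may be slow enough for proton loss to an allylic bromide to compete. The fallback sets out from 10 and replaces solvolysis by stoichiometric halide abstraction in an aprotic medium on a more robust enol silane. Hydrosilylation of 10 with tBuMe2SiH and RhCl(PPh3)3 should give tert-butyl{[(7R)-7-bromo-8-chloro-8-methyl-1-(2-methyl-1,3-dioxolan-2-yl)-3-[2-(2-methyl-1,3-dioxolan-2-yl)ethyl]non-3-en-4-yl]oxy}dimethylsilane F2. Its tertiary chloride is then pulled off with AgOTf in CH2Cl2 at −78 °C in the presence of 2,6-di-tert-butyl-4-methylpyridine, so that the bromonium ion forms next to an enol silane that never meets a proton source. The fallback comes back to the route at 12.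

Step 17. Ionisation at the chlorine-deactivated tertiary carbon may be slow. The cation may lose a proton to give alkenes, or bromide may open the chloronium ion at C10 and so transpose the two halogens. The fallback sets out from 21 and separates activation from substitution. Acylation with trifluoroacetic anhydride and pyridine should give (4R,6S,9R,10R)-4-bromo-10-chloro-5,5,9-trimethyl-1-methylidenespiro[5.5]undecan-9-yl trifluoroacetate F3. F3 is then solvolysed in (CF3)2CHOH containing LiBr and 2,6-di-tert-butyl-4-methylpyridine, where ionisation with chlorine participation and capture by bromide can be driven by the solvent instead of by a reagent. The fallback comes back to the route at 22.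

Further compounds
F1 | step 11 | 1-[(4R,6R,9S,10R)-4-bromo-9-hydroxy-5,5,9-trimethyl-1-methylidenespiro[5.5]undecan-10-yl]ethan-1-one | C=C1CC[C@@H](Br)C(C)(C)[C@@]12CC[C@](C)(O)[C@H](C(C)=O)C2
F2 | step 8 | tert-butyl{[(7R)-7-bromo-8-chloro-8-methyl-1-(2-methyl-1,3-dioxolan-2-yl)-3-[2-(2-methyl-1,3-dioxolan-2-yl)ethyl]non-3-en-4-yl]oxy}dimethylsilane | CC(C)(Cl)[C@H](Br)CCC(O[Si](C)(C)C(C)(C)C)=C(CCC1(C)OCCO1)CCC1(C)OCCO1
F3 | step 17 | (4R,6S,9R,10R)-4-bromo-10-chloro-5,5,9-trimethyl-1-methylidenespiro[5.5]undecan-9-yl trifluoroacetate | C=C1CC[C@@H](Br)C(C)(C)[C@]12CC[C@@](C)(OC(=O)C(F)(F)F)[C@H](Cl)C2
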